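**Strategy**

Everything rests on cutting the O1–C2 bond of the 2,2-dimethyl-2H-pyran ring, which turns C2–C3–C4 back into a prenyl group on C4a of an already complete methylene-bridged dimer. The key step exploits that the future C4, a CH2 on C4a, is benzylic and allylic and lies ortho to the C8a hydroxyl, the one next to acetyl-bearing C8: a single DDQ dehydrogenation creates the C3=C4 alkene and the O1–C2 bond and so closes the pyran ring. Its precursor is the acetylfilicinic acid–phloroacetophenone dimer bearing the C-prenyl group and one MOM ether on the C5 oxygen, which rules out closure on that side. The bridge is laid by a directed Mannich-base coupling, not a statistical formaldehyde condensation.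

Key step: step 6

Remark: the enolised triketone ring is drawn throughout in the tautomer of the target, chromene numbering (O1, C2–C4, C4a, C5–C8, C8a) is used for the aryl half of all dimers, and the target has no stereocentre.

**Route**

Step 1
Reactants: 1 2,4,6-trihydroxyacetophenone (phloroacetophenone); 2 chloromethyl methyl ether
Product: 3 1-[2,6-dihydroxy-4-(methoxymethoxy)phenyl]ethanone
Conditions: MOMCl (1.0 equiv), K2CO3 (1.1 equiv), acetone, 0 °C to rt
Reagents that add atoms: chloromethyl methyl ether 2, COCCl
Why: Williamson-type O-alkylation (MOM protection): the 4-hydroxyl para to the acetyl group is the most acidic one and the only one not hydrogen-bonded to the ketone, so one equivalent of the chloride should cap it first and leave a symmetric diol whose two ring CH positions are equivalent.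

Step 2
Reactants: 3 1-[2,6-dihydroxy-4-(methoxymethoxy)phenyl]ethanone; 4 1-bromo-3-methylbut-2-ene
Product: 5 1-[2,6-dihydroxy-4-(methoxymethoxy)-3-(3-methylbut-2-en-1-yl)phenyl]ethanone
Conditions: prenyl bromide (1.0 equiv), 10% aq. KOH, 0 °C to rt
Reagents that add atoms: 1-bromo-3-methylbut-2-ene 4, CC(C)=CCBr
Why: C-alkylation of an ambident phloroglucinol-type phenoxide (Friedel–Crafts-type C-prenylation): in water the phenoxide oxygens are solvated and tied to the acetyl group, so the soft allylic bromide should be attacked by a ring carbon, the two free carbons being equivalent and the limited amount of bromide curbing a second prenylation.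

Step 3
Reactants: 1 2,4,6-trihydroxyacetophenone; 6 iodomethane
Product: 8 acetylfilicinic acid (2-acetyl-3,5-dihydroxy-4,4-dimethylcyclohexa-2,5-dien-1-one), via C-monomethyl phloroacetophenone 7 (not isolated)
Conditions: MeI (2.5 equiv), NaOMe (3 equiv), MeOH, 0 °C to rt
Reagents that add atoms: iodomethane 6, CI
Why: Dearomatising geminal C-methylation of a phloroglucinol polyanion: the first methyl group enters a free ring carbon and the second the same, now more electron-rich carbon, giving the 4,4-dimethyl dienone, whose vinylogous-acid anion is a weaker nucleophile and should slow a third methylation.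

Step 4
Reactants: 5 1-[2,6-dihydroxy-4-(methoxymethoxy)-3-(3-methylbut-2-en-1-yl)phenyl]ethanone; 9 N,N-dimethylmethyleneiminium iodide (Eschenmoser's salt)
Product: 10 1-[3-[(dimethylamino)methyl]-2,6-dihydroxy-4-(methoxymethoxy)-5-(3-methylbut-2-en-1-yl)phenyl]ethanone
Conditions: Me2N=CH2+ I− (1.2 equiv), K2CO3 (1.5 equiv), CH2Cl2, 0 °C to rt
Reagents that add atoms: N,N-dimethylmethyleneiminium iodide 9, C=[N+](C)C.[I-]
Why: Phenolic Mannich reaction with a preformed iminium salt: the one unsubstituted ring carbon, ortho to a free hydroxyl, should be aminomethylated, and the absence of free formaldehyde in an aprotic solvent avoids diarylmethane formation.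

Step 5
Reactants: 10 1-[3-[(dimethylamino)methyl]-2,6-dihydroxy-4-(methoxymethoxy)-5-(3-methylbut-2-en-1-yl)phenyl]ethanone; 8 acetylfilicinic acid
Product: 12 2-acetyl-6-{[3-acetyl-2,4-dihydroxy-6-(methoxymethoxy)-5-(3-methylbut-2-en-1-yl)phenyl]methyl}-3,5-dihydroxy-4,4-dimethylcyclohexa-2,5-dien-1-one, via ortho-quinone methide 11 (not isolated)
Conditions: 8 (1.2 equiv), 1,4-dioxane, 90 °C, N2
Reagents that add atoms: acetylfilicinic acid 8, CC(=O)C1=C(O)C(C)(C)C(O)=CC1=O
Why: Mannich-base alkylation through an ortho-quinone methide: proton transfer from the acidic triketone to the amine and loss of dimethylamine should give 11, which the enolate of 8 captures by Michael addition at its only free ring carbon, so the methylene carbon comes from one partner alone and symmetric dimers are not expected.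

Step 6
Reactants: 12 2-acetyl-6-{[3-acetyl-2,4-dihydroxy-6-(methoxymethoxy)-5-(3-methylbut-2-en-1-yl)phenyl]methyl}-3,5-dihydroxy-4,4-dimethylcyclohexa-2,5-dien-1-one
Product: 14 2-acetyl-6-{[8-acetyl-7-hydroxy-5-(methoxymethoxy)-2,2-dimethyl-2H-chromen-6-yl]methyl}-3,5-dihydroxy-4,4-dimethylcyclohexa-2,5-dien-1-one, via dienyl ortho-quinone methide 13 (not isolated)
Conditions: DDQ (1.1 equiv, added slowly), dry toluene, rt to 60 °C, N2
Reagents that add atoms: none
Why: DDQ should take a hydride from the prenyl CH2 on C4a (the future C4), giving a cation spread over the ring oxygens and the dimethylallyl terminus, and loss of the C8a–OH proton then gives ortho-quinone methide 13, whose (Z)-1-oxatriene O=C8a–C4a=C4–C3=C2 closes thermally to form O1–C2 and restore the aromatic ring. The closest known reaction type is the DDQ dehydrogenative cyclisation of ortho-prenylphenols to 2,2-dimethyl-2H-chromenes, which is well established on free acylphloroglucinols. The pyran ring is closed by a disrotatory oxa-6π electrocyclisation in a six-membered (endo) sense, and no stereocentre arises because C2 carries two methyl groups. The step needs regioselectivity between the two oxygens flanking C4a, and the MOM ether on the C5 oxygen secures it, since that oxygen cannot become a quinone methide carbonyl and only the C8a hydroxyl is left to close. It also needs chemoselectivity between the two benzylic methylenes: the prenyl CH2 gives a cation reaching a tertiary allylic terminus, whereas the bridge CH2 is shielded by four ortho substituents and attached to an electron-poor triketone ring, so one equivalent of DDQ should discriminate. The enolised triketone and the MOM acetal should be inert to DDQ under dry, neutral conditions.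

Step 7
Reactants: 14 2-acetyl-6-{[8-acetyl-7-hydroxy-5-(methoxymethoxy)-2,2-dimethyl-2H-chromen-6-yl]methyl}-3,5-dihydroxy-4,4-dimethylcyclohexa-2,5-dien-1-one
Product: 15 2-acetyl-6-[(8-acetyl-5,7-dihydroxy-2,2-dimethyl-2H-chromen-6-yl)methyl]-3,5-dihydroxy-4,4-dimethylcyclohexa-2,5-dien-1-one (target)
Conditions: HCl (ca. 1 M, from conc. aq. HCl), MeOH/THF, rt to 40 °C
Reagents that add atoms: none
Why: Acid-catalysed acetal solvolysis (MOM cleavage): the MOM ether sits between two ortho substituents, is twisted out of conjugation and should be released by dilute acid near room temperature, conditions that 2,2-dimethyl-2H-chromenes and the methylene bridge are expected to tolerate, while the fully substituted rings offer no site for the liberated formaldehyde equivalent.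

**Compound list**

1 | 2,4,6-trihydroxyacetophenone (phloroacetophenone) | CC(=O)c1c(O)cc(O)cc1O | starting material
2 | chloromethyl methyl ether | COCCl | starting material
3 | 1-[2,6-dihydroxy-4-(methoxymethoxy)phenyl]ethanone | CC(=O)c1c(O)cc(OCOC)cc1O | intermediate
4 | 1-bromo-3-methylbut-2-ene (prenyl bromide) | CC(C)=CCBr | starting material
5 | 1-[2,6-dihydroxy-4-(methoxymethoxy)-3-(3-methylbut-2-en-1-yl)phenyl]ethanone | CC(=O)c1c(O)cc(OCOC)c(CC=C(C)C)c1O | intermediate
6 | iodomethane | CI | starting material
7 | 1-(2,4,6-trihydroxy-3-methylphenyl)ethanone (formed in the flask, not isolated) | CC(=O)c1c(O)cc(O)c(C)c1O | intermediate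
8 | acetylfilicinic acid, 2-acetyl-3,5-dihydroxy-4,4-dimethylcyclohexa-2,5-dien-1-one | CC(=O)C1=C(O)C(C)(C)C(O)=CC1=O | intermediate
9 | N,N-dimethylmethyleneiminium iodide (Eschenmoser's salt) | C=[N+](C)C.[I-] | starting material
10 | 1-[3-[(dimethylamino)methyl]-2,6-dihydroxy-4-(methoxymethoxy)-5-(3-methylbut-2-en-1-yl)phenyl]ethanone | CC(=O)c1c(O)c(CC=C(C)C)c(OCOC)c(CN(C)C)c1O | intermediate
11 | 2-acetyl-3-hydroxy-5-(methoxymethoxy)-6-methylidene-4-(3-methylbut-2-en-1-yl)cyclohexa-2,4-dien-1-one, ortho-quinone methide (formed in the flask, not isolated) | C=C1C(=O)C(C(C)=O)=C(O)C(CC=C(C)C)=C1OCOC | intermediate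
12 | 2-acetyl-6-{[3-acetyl-2,4-dihydroxy-6-(methoxymethoxy)-5-(3-methylbut-2-en-1-yl)phenyl]methyl}-3,5-dihydroxy-4,4-dimethylcyclohexa-2,5-dien-1-one | CC(=O)C1=C(O)C(C)(C)C(O)=C(Cc2c(O)c(C(C)=O)c(O)c(CC=C(C)C)c2OCOC)C1=O | intermediate
13 | ortho-quinone methide of 12 with C8a as carbonyl and a (Z)-configured 3-methylbut-2-enylidene group on C4a (formed in the flask, not isolated) | CC(=O)C1=C(O)C(C)(C)C(O)=C(CC2=C(OCOC)/C(=C/C=C(C)C)C(=O)C(C(C)=O)=C2O)C1=O | intermediate
14 | 2-acetyl-6-{[8-acetyl-7-hydroxy-5-(methoxymethoxy)-2,2-dimethyl-2H-chromen-6-yl]methyl}-3,5-dihydroxy-4,4-dimethylcyclohexa-2,5-dien-1-one | CC(=O)C1=C(O)C(C)(C)C(O)=C(Cc2c(OCOC)c3C=CC(C)(C)Oc3c(C(C)=O)c2O)C1=O | intermediate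
15 | 2-acetyl-6-[(8-acetyl-5,7-dihydroxy-2,2-dimethyl-2H-chromen-6-yl)methyl]-3,5-dihydroxy-4,4-dimethylcyclohexa-2,5-dien-1-one | CC(=O)C1=C(O)C(C)(C)C(O)=C(Cc2c(O)c3c(c(C(C)=O)c2O)OC(C)(C)C=C3)C1=O | target

**Step count**

Total step count: 7.
Longest linear sequence: 6 steps (1 → 3 → 5 → 10 → 12 → 14 → 15). Acetylfilicinic acid 8 is made in one step from 1 and enters at step 5.

**Steps most likely to fail**

Step 6 (key step). Hydride abstraction at the bridging methylene, or further oxidation of the electron-rich aryl ring, may compete with dehydrogenation of the prenyl group and erode the dimer. The fallback moves the same closure to the monomer, where no bridge exists. It sets out from 5: DDQ in dry toluene should give, under the same MOM control, 1-[7-hydroxy-5-(methoxymethoxy)-2,2-dimethyl-2H-chromen-8-yl]ethanone F1. Aminomethylation of its single free ring carbon with 9 and K2CO3 in CH2Cl2 should give 1-[6-[(dimethylamino)methyl]-7-hydroxy-5-(methoxymethoxy)-2,2-dimethyl-2H-chromen-8-yl]ethanone F2. Heating F2 with 8 in 1,4-dioxane, by the quinone methide mechanism of step 5, should deliver 14, where the fallback comes back to the route before step 7.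

Step 2. O-alkylation, double or geminal C-prenylation, and hydrolysis of the bromide in aqueous base may leave little mono-C-prenyl product. The fallback replaces direct C-alkylation by O-alkylation and sigmatropic transfer. It sets out from 3: Williamson etherification of one of the two equivalent hydroxyls with 4 (K2CO3, acetone, reflux) should give 1-[2-hydroxy-4-(methoxymethoxy)-6-(3-methylbut-2-en-1-yloxy)phenyl]ethanone F3. Heating F3 in N,N-diethylaniline at about 190 °C should bring about a Claisen–Cope sequence: a [3,3] shift to the neighbouring free ring carbon, a second [3,3] shift to the para carbon, then enolisation. This places an unrearranged prenyl group between the hydroxyl and the MOM ether, and the fallback comes back to the route at 5.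

Step 5. Elimination of dimethylamine from the hindered benzylic amine may be sluggish, or methylene exchange between the partners may give symmetric dimers. The fallback reverses the roles of the two halves. It sets out from 8: aminomethylation with 9 (K2CO3, CH2Cl2) should give 2-acetyl-6-[(dimethylamino)methyl]-3,5-dihydroxy-4,4-dimethylcyclohexa-2,5-dien-1-one F4. Warming F4 with 5 in 1,4-dioxane should expel dimethylamine to unmask a methylene-triketone Michael acceptor, which the free ring carbon of 5 attacks in a Friedel–Crafts-type conjugate addition. The fallback comes back to the route at 12.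

**Further compounds**

F1 | step 6 | 1-[7-hydroxy-5-(methoxymethoxy)-2,2-dimethyl-2H-chromen-8-yl]ethanone | CC(=O)c1c(O)cc(OCOC)c2C=CC(C)(C)Oc12
F2 | step 6 | 1-[6-[(dimethylamino)methyl]-7-hydroxy-5-(methoxymethoxy)-2,2-dimethyl-2H-chromen-8-yl]ethanone | CC(=O)c1c(O)c(CN(C)C)c(OCOC)c2C=CC(C)(C)Oc12
F3 | step 2 | 1-[2-hydroxy-4-(methoxymethoxy)-6-(3-methylbut-2-en-1-yloxy)phenyl]ethanone | CC(=O)c1c(O)cc(OCOC)cc1OCC=C(C)C
F4 | step 5 | 2-acetyl-6-[(dimethylamino)methyl]-3,5-dihydroxy-4,4-dimethylcyclohexa-2,5-dien-1-one | CC(=O)C1=C(O)C(C)(C)C(O)=C(CN(C)C)C1=O
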